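**Plan**
Retrosynthesis cuts, in this order: the C6 oxygen (allylic acetate to C–H), the C3/C6 carbonyls, the C9–C11 bond (C9 enol triflate plus alkylzinc), then ring A at C1–C10 and C4–C5 by a retro-[4+2].
This leaves 2,6-dimethyl-1,4-benzoquinone (all of ring B with C17 and C20) and the silyl dienol ether of isopropyl vinyl ketone (C1–C4, C18, C19, O3).
The cycloaddition is possible because, with C6 and C9 as ketones, C5=C10 is a quinone C=C, and ring A carries its oxygen on C3 next to the C4 gem-dimethyl group, the pattern a 3-silyloxy-4-methylpenta-1,3-diene leaves behind.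
Forward: ring B is bought as the quinone, ring A is annulated onto it in one Diels–Alder step, and the C11–C16 chain (from (S)-citronellol after loss of its C6–C8) is then joined at C9 by Negishi coupling.
Helpers: the C6 carbonyl (activation, C5 epimerisation, moving the alkene into C7=C8) leaves at the end as an allylic acetate; the C9 carbonyl becomes the triflate; the silyl enol ether masks the C3 ketone.
Stereochemistry: C10 from the chiral catalyst; C5 by equilibration to the trans fusion; C9 by axial γ-protonation anti to C20; C3 by axial hydride delivery; C13 from the chiral pool.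

Key step: step 3

Remark: labdane numbering is used for all bicyclic compounds (ring A = C1–C5, C10; ring B = C5–C10; C17 on C8, C18/C19 on C4, C20 on C10; chain C11–C16); α is the face opposite to C20.
Assumption: the (R)-configured oxazaborolidinium catalyst is taken to leave open the quinone face that gives (4aR,8aS)-5; if the sense is the reverse, the catalyst from (S)-diphenylprolinol is used and nothing else changes.

Step 1
Reactants: 1 N-methoxy-N-methyl-2-methylpropanamide
Product: 2 4-methylpent-1-en-3-one
Conditions: CH2=CHMgBr (1.2 equiv), THF, 0 °C; inverse quench into cold 2 M HCl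
Reagents that add atoms: vinylmagnesium bromide, C=C[Mg]Br
Why: Weinreb ketone synthesis, in which the chelated tetrahedral intermediate stops at the ketone stage and the acidic quench keeps the released N,O-dimethylhydroxylamine from adding to the vinyl ketone.

Step 2
Reactants: 2 4-methylpent-1-en-3-one
Product: 3 triisopropyl[(4-methylpenta-1,3-dien-3-yl)oxy]silane
Conditions: i-Pr3SiOSO2CF3 (1.1 equiv), Et3N (1.5 equiv), CH2Cl2, 0 → 23 °C
Reagents that add atoms: triisopropylsilyl trifluoromethanesulfonate, CC(C)[Si](C(C)C)(C(C)C)OS(=O)(=O)C(F)(F)F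
Why: soft enolisation and O-silylation can only occur at the isopropyl methine (the sole sp3 α-hydrogen), and the product has no E/Z isomers because C4 carries two methyl groups.

Step 3
Reactants: 3 triisopropyl[(4-methylpenta-1,3-dien-3-yl)oxy]silane; 4 2,6-dimethyl-1,4-benzoquinone
Product: 5 cis-fused cycloadduct (4aR,8aS)-2,5,5,8a-tetramethyl-6-(triisopropylsilyloxy)-4a,5,8,8a-tetrahydronaphthalene-1,4-dione
Conditions: (R)-3,3-diphenyl-1-(2-methylphenyl)tetrahydro-1H,3H-pyrrolo[1,2-c][1,3,2]oxazaborole·HN(SO2CF3)2 (20 mol%), 3 (1.3 equiv), CH2Cl2, −78 → −20 °C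
Reagents that add atoms: none
Why: Proposed new method: the boron cation binds the unhindered C6 carbonyl of 4 (flanked by two CH groups), lowers the LUMO of the adjacent C5=C10 bond and screens one of its faces with an aryl group, so that 3 adds suprafacially in a concerted but asynchronous [4+2] cycloaddition in which bonding of the unhindered CH2 terminus C1 to the β-carbon C10 runs ahead of C4–C5 bonding, the positive charge building up on the C2–C4 allyl unit being carried by the two methyl groups on C4. The closest known reaction type is the chiral oxazaborolidinium-catalysed Diels–Alder reaction of 2,5- and 2,6-dialkyl-1,4-benzoquinones with 2-silyloxybuta-1,3-dienes, which has not been shown for a diene with a fully substituted, cis-methylated terminus or for this orientation of the silyloxy group. Ring A is closed as a six-membered carbocycle by intermolecular [4+2] annulation onto the preformed ring B, both σ-bonds forming on the same face of the quinone. C10 and C5 are set cis to each other by the suprafacial mode and in the absolute sense by the catalyst, while C1 and C4 are not stereogenic, so no endo/exo question arises. The step needs regio-, site- and enantioselectivity: the CMe2 terminus can only bond to the hydrogen-bearing C5 because the alternative would join two fully substituted carbons, and this is also the orientation of the uncatalysed reaction (nucleophilic enol ether carbon C4 onto C5, which is β to the C9 carbonyl); the two C=C bonds of 4 are equivalent by its twofold axis, and a second cycloaddition is not expected at the trisubstituted C7=C8 bond of 5.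

Step 4
Reactants: 5 cis-fused cycloadduct
Product: 6 trans-fused enedione (4aS,8aS)-2,5,5,8a-tetramethyl-6-(triisopropylsilyloxy)-4a,5,8,8a-tetrahydronaphthalene-1,4-dione
Conditions: 1,8-diazabicyclo[5.4.0]undec-7-ene (0.2 equiv), CH2Cl2, 23 °C
Reagents that add atoms: none
Why: reversible deprotonation at C5, the only enolisable position, gives the cross-conjugated C6 enolate, and reprotonation should funnel the material to the trans-fused isomer (5α-H), in which neither C4 methyl group is pressed against ring B as it is in both chair-like forms of the cis isomer (the classical base epimerisation of angularly methylated quinone Diels–Alder adducts).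

Step 5
Reactants: 6 trans-fused enedione
Product: 8 enol triflate (4aS,8aS)-2,5,5,8a-tetramethyl-4-oxo-6-(triisopropylsilyloxy)-3,4,4a,5,8,8a-hexahydronaphthalen-1-yl trifluoromethanesulfonate, via lithium C9-enolate 7 (not isolated)
Conditions: LiBH(s-Bu)3 (1.05 equiv), THF, −78 °C; then PhN(SO2CF3)2 (1.2 equiv), −78 → 0 °C
Reagents that add atoms: N-phenylbis(trifluoromethanesulfonimide), O=S(=O)(N(c1ccccc1)S(=O)(=O)C(F)(F)F)C(F)(F)F
Why: conjugate reduction of the enedione by the bulky borohydride should place hydride on the unsubstituted C7 (β to the C9 carbonyl) and not on the methyl-bearing C8 or 1,2 on the shielded carbonyls, and the regiodefined C9 enolate is then O-sulfonylated (reductive enol triflate formation) while the silyl enol ether stays inert.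

Step 6
Reactants: 9 (S)-citronellol
Product: 10 (S)-citronellyl acetate
Conditions: Ac2O (1.3 equiv), pyridine, 4-(dimethylamino)pyridine (5 mol%), CH2Cl2, 23 °C
Reagents that add atoms: acetic anhydride, CC(=O)OC(C)=O
Why: standard acylation of a primary alcohol, which installs the C15 acetate of the target at the outset and leaves the C13 stereocentre untouched.

Step 7
Reactants: 10 (S)-citronellyl acetate
Product: 11 (4S)-6-acetoxy-4-methylhexanoic acid
Conditions: RuCl3·H2O (2 mol%), NaIO4 (4 equiv), EtOAc/MeCN/H2O, 23 °C
Reagents that add atoms: sodium periodate, [Na+].[O-]I(=O)(=O)=O; water, O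
Why: RuO4-catalysed oxidative cleavage of the trisubstituted alkene gives the carboxylic acid and acetone directly, with the acetate and the remote stereocentre unaffected.

Step 8
Reactants: 11 (4S)-6-acetoxy-4-methylhexanoic acid
Product: 12 (3R)-5-iodo-3-methylpentyl acetate
Conditions: PhI(OAc)2 (0.6 equiv), I2 (0.55 equiv), cyclohexane, hν (tungsten lamp), reflux
Reagents that add atoms: iodine, II
Why: Hunsdiecker-type photochemical iododecarboxylation via the acyl hypoiodite and a primary alkyl radical removes the one surplus carbon, and the stereocentre two bonds from the radical is not involved (the descriptor changes to R only by priority).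

Step 9
Reactants: 12 (3R)-5-iodo-3-methylpentyl acetate; 8 enol triflate
Product: 14 (13S)-6-oxo-3-(triisopropylsilyloxy)labda-2,8-dien-15-yl acetate, via alkylzinc iodide 13 (not isolated)
Conditions: Zn dust (1.5 equiv, activated with BrCH2CH2Br and Me3SiCl), LiCl, THF, 40 °C; then 8, Pd(OAc)2 (5 mol%), 2-dicyclohexylphosphino-2′,6′-dimethoxybiphenyl (10 mol%), THF, 50 °C
Reagents that add atoms: none
Why: Negishi sp2–sp3 coupling, in which the alkylzinc iodide tolerates ketone, acetate and silyl enol ether, hindered 2,6,6-trisubstituted cyclohexenyl triflates are competent partners with an electron-rich biarylphosphine on zerovalent palladium, and the neutral medium avoids enolisation towards C7.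

Step 10
Reactants: 14 (13S)-6-oxo-3-(triisopropylsilyloxy)labda-2,8-dien-15-yl acetate
Product: 15 (13S)-3,6-dioxolabd-7-en-15-yl acetate (5α-H and 9α-H)
Conditions: 2 M aq. HCl/THF (1:4), 23 °C, stopped at full conversion
Reagents that add atoms: none
Why: C-protonation of the silyl enol ether frees the C3 ketone, and through the C6 dienol the β,γ-unsaturated ketone isomerises to the conjugated 7-en-6-one with axial γ-protonation at C9 from the α-face, anti to the axial C20 methyl (as in the acid isomerisation of steroidal 5(10)-en-3-ones), which makes the side chain β-equatorial; the enone re-enolises through C9 only slowly.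

Step 11
Reactants: 15 (13S)-3,6-dioxolabd-7-en-15-yl acetate
Product: 16 (13S)-3β,6β-dihydroxylabd-7-en-15-yl acetate
Conditions: NaBH4 (2 equiv), CeCl3·7H2O (1 equiv), MeOH, −40 → 0 °C
Reagents that add atoms: none
Why: Luche reduction adds hydride 1,2 to the enone and to the C3 ketone from the α-face (the β-face is blocked by the axial 4β and 10β methyl groups), which should give the equatorial 3β-alcohol as is usual for 4,4-dimethyl-3-ketones and the pseudoaxial 6β allylic alcohol, while the primary acetate survives.

Step 12
Reactants: 16 (13S)-3β,6β-dihydroxylabd-7-en-15-yl acetate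
Product: 17 (13S)-labd-7-ene-3β,6β,15-triyl triacetate
Conditions: Ac2O (6 equiv), Et3N, 4-(dimethylamino)pyridine (0.5 equiv), CH2Cl2, 40 °C
Reagents that add atoms: acetic anhydride, CC(=O)OC(C)=O
Why: nucleophilic-catalysed acylation is needed for the hindered 6β-hydroxyl, and any C15 alcohol set free in steps 10 and 11 is re-esterified here.

Step 13
Reactants: 17 (13S)-labd-7-ene-3β,6β,15-triyl triacetate
Product: 18 (13S)-labd-7-ene-3β,15-diyl diacetate (target)
Conditions: Pd(PPh3)4 (5 mol%), Bu3SnH (1.5 equiv), THF, 23 → 50 °C
Reagents that add atoms: none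
Why: zerovalent palladium ionises only the allylic, pseudoaxial 6β-acetate (anti, from the α-face) to the C6–C7–C8 π-allyl complex, and tin hydride should transfer hydride through palladium to the less substituted terminus C6, so that the trisubstituted C7=C8 bond stays and the non-allylic C3 and C15 acetates are untouched (palladium-catalysed hydrogenolysis of allylic acetates).

**Compound list**
1 | N-methoxy-N-methyl-2-methylpropanamide | CC(C)C(=O)N(C)OC | starting material
2 | 4-methylpent-1-en-3-one | C=CC(=O)C(C)C | intermediate
3 | triisopropyl[(4-methylpenta-1,3-dien-3-yl)oxy]silane | C=CC(O[Si](C(C)C)(C(C)C)C(C)C)=C(C)C | intermediate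
4 | 2,6-dimethyl-1,4-benzoquinone | CC1=CC(=O)C=C(C)C1=O | starting material
5 | (4aR,8aS)-2,5,5,8a-tetramethyl-6-(triisopropylsilyloxy)-4a,5,8,8a-tetrahydronaphthalene-1,4-dione; cis-fused (5β-H, 10β-CH3) | O=C1C(C)=CC(=O)[C@@H]2C(C)(C)C(O[Si](C(C)C)(C(C)C)C(C)C)=CC[C@]12C | intermediate
6 | (4aS,8aS)-2,5,5,8a-tetramethyl-6-(triisopropylsilyloxy)-4a,5,8,8a-tetrahydronaphthalene-1,4-dione; trans-fused (5α-H, 10β-CH3) | O=C1C(C)=CC(=O)[C@H]2C(C)(C)C(O[Si](C(C)C)(C(C)C)C(C)C)=CC[C@]12C | intermediate
7 | lithium C9-enolate of the 7,8-dihydro derivative of 6 (C8=C9–OLi, C6 ketone) | [Li]OC1=C(C)CC(=O)[C@H]2C(C)(C)C(O[Si](C(C)C)(C(C)C)C(C)C)=CC[C@]12C | intermediate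
8 | (4aS,8aS)-2,5,5,8a-tetramethyl-4-oxo-6-(triisopropylsilyloxy)-3,4,4a,5,8,8a-hexahydronaphthalen-1-yl trifluoromethanesulfonate | O=S(=O)(OC1=C(C)CC(=O)[C@H]2C(C)(C)C(O[Si](C(C)C)(C(C)C)C(C)C)=CC[C@]12C)C(F)(F)F | intermediate
9 | (S)-citronellol, (3S)-3,7-dimethyloct-6-en-1-ol | OCC[C@@H](C)CCC=C(C)C | starting material
10 | (S)-citronellyl acetate | CC(=O)OCC[C@@H](C)CCC=C(C)C | intermediate
11 | (4S)-6-acetoxy-4-methylhexanoic acid | CC(=O)OCC[C@@H](C)CCC(=O)O | intermediate
12 | (3R)-5-iodo-3-methylpentyl acetate | CC(=O)OCC[C@@H](C)CCI | intermediate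
13 | [(3R)-5-acetoxy-3-methylpentyl]zinc iodide | CC(=O)OCC[C@@H](C)CC[Zn]I | intermediate
14 | (13S)-6-oxo-3-(triisopropylsilyloxy)labda-2,8-dien-15-yl acetate (5α-H, 10β-CH3) | CC(=O)OCC[C@@H](C)CCC1=C(C)CC(=O)[C@H]2C(C)(C)C(O[Si](C(C)C)(C(C)C)C(C)C)=CC[C@]12C | intermediate
15 | (13S)-3,6-dioxolabd-7-en-15-yl acetate (5α-H, 9α-H) | CC(=O)OCC[C@@H](C)CC[C@H]1C(C)=CC(=O)[C@H]2C(C)(C)C(=O)CC[C@]12C | intermediate
16 | (13S)-3β,6β-dihydroxylabd-7-en-15-yl acetate | CC(=O)OCC[C@@H](C)CC[C@H]1C(C)=C[C@@H](O)[C@H]2C(C)(C)[C@@H](O)CC[C@]12C | intermediate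
17 | (13S)-labd-7-ene-3β,6β,15-triyl triacetate | CC(=O)OCC[C@@H](C)CC[C@H]1C(C)=C[C@@H](OC(C)=O)[C@H]2C(C)(C)[C@@H](OC(C)=O)CC[C@]12C | intermediate
18 | (13S)-labd-7-ene-3β,15-diyl diacetate, (3S,5R,9S,10R,13S) | CC(=O)OCC[C@@H](C)CC[C@H]1C(C)=CC[C@H]2C(C)(C)[C@@H](OC(C)=O)CC[C@]12C | target

**Count and risks**
Total: 13 steps. Longest linear sequence: 10 steps (steps 1–5 and 9–13).

Step 3 (bears the label) is the most likely to fail. The cis-methyl group of 3 disfavours the s-cis conformer and may slow the cycloaddition, the acidic catalyst may desilylate 3 or divert it into Mukaiyama–Michael addition, and face discrimination may be poor. The fallback sets out from 3 and 4 and uses the uncatalysed thermal Diels–Alder reaction (toluene, 100 °C, sealed tube, or 12 kbar in CH2Cl2), whose polarity is matched (C4 onto C5). It should give 5 together with its enantiomer, the (4aS,8aR)-cycloadduct F1. Epimerisation as in step 4 then gives 6 together with its enantiomer, the (4aR,8aR)-enedione F2. The two are separated by preparative chromatography on a chiral stationary phase, and the route is rejoined at 6.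

Step 10 is the second risk: kinetic control at C9 may be lost if the conjugated enone re-enolises through C9 and drifts to the 9-epimer, or the isomerisation may stall. The fallback sets out from 14 and replaces the equilibrating acid catalysis by an irreversible protonation of a defined dienol ether. Me3SiOSO2CF3/Et3N (CH2Cl2, 0 °C) should give the extended silyl dienol ether (13S)-6-(trimethylsilyloxy)-3-(triisopropylsilyloxy)labda-2,6,8-trien-15-yl acetate F3. Cold aqueous HCl in THF (−40 °C) should then protonate it at the γ-terminus C9 from the α-face and cleave both silyl enol ethers, which returns to the route at 15.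

Step 13 is the third risk: hydride may be delivered to the wrong allyl terminus (C8), the π-allyl complex may lose a β-hydrogen to give dienes, or the hindered acetate may ionise slowly. The fallback sets out from 16 and uses ionic deoxygenation of the allylic alcohol (Et3SiH, BF3·OEt2, CH2Cl2, −78 → −40 °C), in which the silane should attack the less hindered terminus C6 of the allyl cation. This gives (13S)-3β-hydroxylabd-7-en-15-yl acetate F4, and acetylation (Ac2O, pyridine) returns to the route at 18.

Further compounds
F1 | step 3 | (4aS,8aR)-2,5,5,8a-tetramethyl-6-(triisopropylsilyloxy)-4a,5,8,8a-tetrahydronaphthalene-1,4-dione (enantiomer of 5) | O=C1C(C)=CC(=O)[C@H]2C(C)(C)C(O[Si](C(C)C)(C(C)C)C(C)C)=CC[C@@]12C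
F2 | step 3 | (4aR,8aR)-2,5,5,8a-tetramethyl-6-(triisopropylsilyloxy)-4a,5,8,8a-tetrahydronaphthalene-1,4-dione (enantiomer of 6) | O=C1C(C)=CC(=O)[C@@H]2C(C)(C)C(O[Si](C(C)C)(C(C)C)C(C)C)=CC[C@@]12C
F3 | step 10 | (13S)-6-(trimethylsilyloxy)-3-(triisopropylsilyloxy)labda-2,6,8-trien-15-yl acetate | CC(=O)OCC[C@@H](C)CCC1=C(C)C=C(O[Si](C)(C)C)[C@H]2C(C)(C)C(O[Si](C(C)C)(C(C)C)C(C)C)=CC[C@]12C
F4 | step 13 | (13S)-3β-hydroxylabd-7-en-15-yl acetate | CC(=O)OCC[C@@H](C)CC[C@H]1C(C)=CC[C@H]2C(C)(C)[C@@H](O)CC[C@]12C
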